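**Retrosynthetic overview** (drimane numbering: ring A = C1–C5/C10, ring B = C5–C10, C11 = OCH2 on C9, C12 = methylene carbon on C8)
1. The last C–C bond is C9–C11. A Δ8(9) allylsilane is aryloxymethylated (SE2') with the chloromethyl ether of isofraxidin, which also creates C8=C12 and sets C9.
2. The ring A oxygen pattern (C2 acetate on the face of the C10 methyl, C3 ketone) comes from a plain 3-ketone. The sequence is autoxidation to the diosphenol, hydride reduction, orthoacetate opening and oxidation.
3. Key disconnection: C6–C7 and C5–C10 are formed together by an auxiliary-controlled intramolecular Diels–Alder reaction of an acyclic trienimide. Rings A and B form at the same time, and the acyl carbon on C6 is then excised by hydrolysis and Barton decarboxylation.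
4. Enabling feature: in ring B the methylene-bearing C8 lies between C7H2 and C9, so C7–C8–C9–C10 is a latent 2-(silylmethyl)diene and C5–C6 is its dienophile. The four ring A carbons C1–C4 (C3 ketone, C4 gem-dimethyl) already tie C10 to C5 as the tether.
5. The trienimide is built linearly from 4-pentyn-1-ol, an isobutyraldehyde enamine, a phosphonoacetyl oxazolidinone and 2-bromoallyltrimethylsilane.

Key step: step 7

Remark: the target is read as (2R,5S,9S,10R), a trans-decalin with the C10 methyl and the C2 acetoxy group on one face and H5 and the axial C9 CH2OAr group on the other. Isofraxidin, (R)-4-benzyloxazolidin-2-one, 2-bromoallyltrimethylsilane and 4-(2-methylprop-1-en-1-yl)morpholine are taken as purchasable.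

**Step 1**
Reactants: 1 4-pentyn-1-ol
Product: 3 (E)-5-iodo-4-methylpent-4-en-1-ol, via alkenylalane 2 (not isolated)
Conditions: AlMe3 (3 equiv), Cp2ZrCl2 (0.25 equiv), CH2Cl2, 0 °C to rt; I2, THF, −30 °C; aq. potassium sodium tartrate
Reagents that add atoms: trimethylaluminium C[Al](C)C; iodine II
Why: Negishi carboalumination adds methyl and aluminium syn to the terminal alkyne and iodinolysis keeps the geometry, which fixes the E geometry of the later C9=C10 bond.

**Step 2**
Reactants: 3 (E)-5-iodo-4-methylpent-4-en-1-ol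
Product: 5 (E)-5-iodo-4-methylpent-4-enoic acid, via aldehyde 4 (not isolated)
Conditions: TEMPO (0.2 equiv), PhI(OAc)2 (2.2 equiv), MeCN–H2O 1:1, rt
Reagents that add atoms: water O
Why: The oxoammonium (TEMPO/PhI(OAc)2) oxidation takes a primary alcohol through the hydrated aldehyde to the acid and leaves the vinyl iodide untouched.

**Step 3**
Reactants: 5 (E)-5-iodo-4-methylpent-4-enoic acid; 6 4-(2-methylprop-1-en-1-yl)morpholine
Product: 9 (E)-7-iodo-2,2,6-trimethyl-3-oxohept-6-enal, via acid chloride 7 (not isolated), via acyl iminium chloride 8 (not isolated)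
Conditions: (COCl)2, DMF (cat.), CH2Cl2, 0 °C to rt, evaporate; 6, Et2O, 0 °C to reflux; H2O, rt
Reagents that add atoms: water O
Why: Stork enamine C-acylation of a β,β-disubstituted enamine gives an iminium salt that cannot tautomerise, so hydrolysis delivers the 2,2-dimethyl-3-oxo aldehyde and forms the C3–C4 bond at the quaternary carbon.

**Step 4**
Reactants: 10 diethylphosphonoacetic acid; 11 (R)-4-benzyloxazolidin-2-one
Product: 13 (R)-4-benzyl-3-[2-(diethoxyphosphoryl)acetyl]oxazolidin-2-one, via mixed pivalic anhydride 12 (not isolated)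
Conditions: PivCl, Et3N, THF, −20 °C; then LiCl, 11, −20 °C to rt
Reagents that add atoms: none
Why: N-acylation of an oxazolidinone through the mixed pivalic anhydride with LiCl assistance is a standard acylation that does not touch the auxiliary stereocentre.

**Step 5**
Reactants: 9 (E)-7-iodo-2,2,6-trimethyl-3-oxohept-6-enal; 13 (R)-4-benzyl-3-[2-(diethoxyphosphoryl)acetyl]oxazolidin-2-one
Product: 14 (R)-4-benzyl-3-[(2E,8E)-9-iodo-4,4,8-trimethyl-5-oxonona-2,8-dienoyl]oxazolidin-2-one
Conditions: LiCl, iPr2NEt, MeCN, rt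
Reagents that add atoms: none
Why: Horner–Wadsworth–Emmons olefination under Masamune–Roush conditions is mild enough for the non-enolisable β-keto aldehyde, reacts only at the aldehyde and gives the E-enoyl imide (the C5=C6 dienophile).

**Step 6**
Reactants: 14 (R)-4-benzyl-3-[(2E,8E)-9-iodo-4,4,8-trimethyl-5-oxonona-2,8-dienoyl]oxazolidin-2-one; 15 2-bromoallyltrimethylsilane
Product: 18 (R)-4-benzyl-3-[(2E,8E)-4,4,8-trimethyl-5-oxo-10-(trimethylsilylmethyl)undeca-2,8,10-trienoyl]oxazolidin-2-one, via alkenylmagnesium bromide 16 (not isolated), via alkenylzinc bromide 17 (not isolated)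
Conditions: 15, Mg, THF, rt; ZnBr2 (excess), THF, 0 °C; then 14, Pd(PPh3)4 (5 mol%), THF, rt
Reagents that add atoms: none
Why: Negishi coupling of an alkenyl iodide with an alkenylzinc halide keeps the alkene geometry and tolerates ketone and imide, which gives the 2-(silylmethyl)-1,3-diene with the chain trans to C8 and the methyl inside.

**Step 7**
Reactants: 18 (R)-4-benzyl-3-[(2E,8E)-4,4,8-trimethyl-5-oxo-10-(trimethylsilylmethyl)undeca-2,8,10-trienoyl]oxazolidin-2-one
Product: 19 (R)-4-benzyl-3-{[(5S,6R,10S)-3-oxo-12-trimethylsilyl-11-nordrim-8-en-6-yl]carbonyl}oxazolidin-2-one (trans-fused; C10 methyl anti to H5; C6 acyl equatorial and cis to H5)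
Conditions: Me2AlCl (3 equiv), CH2Cl2 (0.01 M), −30 to 0 °C; aq. potassium sodium tartrate
Reagents that add atoms: none
Why: Me2AlCl turns the imide into the cationic chelate in which an AlMe2 unit binds both carbonyl groups, which lowers the LUMO of the C5=C6 bond so that it adds suprafacially, in a concerted but asynchronous [4+2] cycloaddition, to C10 and C7 of the s-cis diene and forms C5–C10 and C6–C7 in the same event. The closest known reaction type is the Lewis acid promoted asymmetric intramolecular Diels–Alder reaction of (2E,8E)-undeca-2,8,10-trienoyl oxazolidinones to trans-fused octalins. Ring B closes as the six-membered cycloaddition ring that holds both new bonds, and ring A closes through the C5–C10 bond alone as a six-membered carbocycle in the fused mode imposed by the four-atom C1–C4 tether, whose C4 gem-dimethyl group favours the folded rotamer. C5 and C6 are set by attack on the C6 Re face of the s-cis chelated enoyl unit (the face turned away from the benzyl group of the (R)-auxiliary) together with the E dienophile geometry, and C10 is set by the E geometry of C9=C10 (tether outside, methyl inside) together with the endo position of the chelated acyl group, which places the C10 methyl anti to H5. The step needs endo over exo selectivity, face selectivity, a populated s-cis diene and cycloaddition in preference to Lewis acid damage of the silane; these are secured respectively by the cationic chelate (the first two), by allylic strain between the inside methyl and the C8 CH2SiMe3 group in the s-trans form, and by proton-scavenging Me–Al bonds, dilution and low temperature. The new C8=C9 bond carries CH2SiMe3 on C8, so the cycloadduct is already the allylsilane that later accepts C11 at C9.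

**Step 8**
Reactants: 19 (R)-4-benzyl-3-{[(5S,6R,10S)-3-oxo-12-trimethylsilyl-11-nordrim-8-en-6-yl]carbonyl}oxazolidin-2-one
Product: 21 (5S,6R,10S)-3-oxo-12-trimethylsilyl-11-nordrim-8-ene-6-carboxylic acid, via peroxy acid 20 (not isolated)
Conditions: LiOH, H2O2, THF–H2O, 0 °C; aq. Na2SO3; cold 1 M HCl to pH 3
Reagents that add atoms: hydrogen peroxide OO
Why: Hydroperoxide cleavage of N-acyl oxazolidinones attacks the exocyclic carbonyl selectively, the auxiliary is released intact, and the hindered ketone and the allylsilane are inert to cold basic peroxide.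

**Step 9**
Reactants: 21 (5S,6R,10S)-3-oxo-12-trimethylsilyl-11-nordrim-8-ene-6-carboxylic acid
Product: 23 (5S,10S)-12-trimethylsilyl-11-nordrim-8-en-3-one, via thiohydroxamate ester 22 (not isolated)
Conditions: 1-hydroxypyridine-2(1H)-thione, DCC, DMAP (cat.), CH2Cl2, dark, 0 °C to rt; then t-BuSH, toluene, visible light, rt
Reagents that add atoms: none
Why: In the Barton reductive decarboxylation the thiohydroxamate ester fragments to the secondary C6 radical, which takes hydrogen from the thiol, so the activating carbon leaves under neutral conditions that spare the allylsilane, C5 and C10.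

**Step 10**
Reactants: 23 (5S,10S)-12-trimethylsilyl-11-nordrim-8-en-3-one
Product: 24 (5S,10S)-2-hydroxy-12-trimethylsilyl-11-nordrima-1,8-dien-3-one (diosphenol)
Conditions: KOtBu, O2 (1 atm), t-BuOH–THF, rt; cold 1 M HCl
Reagents that add atoms: dioxygen O=O
Why: Base-mediated autoxidation of a ketone can occur only at C2 because C4 is quaternary, and it gives the diosphenol as is typical of 4,4-dimethyl-3-keto terpenoids.

**Step 11**
Reactants: 24 (5S,10S)-2-hydroxy-12-trimethylsilyl-11-nordrima-1,8-dien-3-one
Product: 25 (2R,3S,5S,10S)-12-trimethylsilyl-11-nordrim-8-ene-2,3-diol (both hydroxyl groups on the face of the C10 methyl; C2–OH axial; C3–OH equatorial)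
Conditions: NaBH4, MeOH–THF, 0 °C to rt
Reagents that add atoms: none
Why: Borohydride reduction of the diosphenol through its keto tautomers delivers both hydrides from the face opposite the axial C10 and C4 methyl groups, which sets C2 and C3 with both oxygens on the methyl-bearing face.

**Step 12**
Reactants: 25 (2R,3S,5S,10S)-12-trimethylsilyl-11-nordrim-8-ene-2,3-diol
Product: 27 (2R,3S,5S,10S)-3-hydroxy-12-trimethylsilyl-11-nordrim-8-en-2-yl acetate, via cyclic orthoacetate 26 (not isolated)
Conditions: MeC(OMe)3, PPTS (cat.), CH2Cl2, rt; then 80% aq. AcOH, 0 °C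
Reagents that add atoms: trimethyl orthoacetate CC(OC)(OC)OC; water O
Why: Orthoester exchange with the cis-diol followed by mild hydrolysis opens the cyclic orthoacetate under stereoelectronic control to the axial ester and the equatorial alcohol, which places the acetate on O2 without touching C2 or C3.

**Step 13**
Reactants: 27 (2R,3S,5S,10S)-3-hydroxy-12-trimethylsilyl-11-nordrim-8-en-2-yl acetate
Product: 28 (2R,5S,10S)-3-oxo-12-trimethylsilyl-11-nordrim-8-en-2-yl acetate
Conditions: Dess–Martin periodinane, NaHCO3, CH2Cl2, 0 °C to rt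
Reagents that add atoms: none
Why: Dess–Martin oxidation converts the equatorial C3 alcohol into the ketone under buffered, non-epimerising conditions, so the axial C2 acetate keeps its configuration.

**Step 14**
Reactants: 29 isofraxidin (7-hydroxy-6,8-dimethoxycoumarin)
Product: 30 6,8-dimethoxy-7-[(methylsulfanyl)methoxy]coumarin
Conditions: NaH, ClCH2SMe, NaI (cat.), DMF, 0 °C to rt
Reagents that add atoms: chloromethyl methyl sulfide CSCCl
Why: Williamson-type O-alkylation of the acidic phenoxide gives the O,S-acetal, and the non-nucleophilic base does not open the lactone.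

**Step 15**
Reactants: 30 6,8-dimethoxy-7-[(methylsulfanyl)methoxy]coumarin
Product: 31 7-(chloromethoxy)-6,8-dimethoxycoumarin
Conditions: SO2Cl2 (1.0 equiv), CH2Cl2, −20 to 0 °C; evaporate, use at once
Reagents that add atoms: sulfuryl chloride O=S(=O)(Cl)Cl
Why: Chlorinolysis of an aryl O,S-acetal (chlorosulfonium formation and C–S cleavage) is the standard entry to aryl chloromethyl ethers, and everything formed beside the product is volatile.

**Step 16**
Reactants: 28 (2R,5S,10S)-3-oxo-12-trimethylsilyl-11-nordrim-8-en-2-yl acetate; 31 7-(chloromethoxy)-6,8-dimethoxycoumarin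
Product: 32 (2R,5S,9S,10R)-11-[(6,8-dimethoxy-2-oxo-2H-chromen-7-yl)oxy]-3-oxodrim-8(12)-en-2-yl acetate (target)
Conditions: SnCl4 (2 equiv), 2,6-di-tert-butylpyridine, CH2Cl2, −78 °C; aq. NaHCO3
Reagents that add atoms: none
Why: In this Hosomi–Sakurai-type alkylation of an allylsilane with an α-chloro ether, SnCl4 ionises 31 to the aryloxymethyl cation, C9 attacks it axially on the face anti to the C10 methyl (SE2'), and loss of silicon from the β-silyl cation at C8 gives C8=C12, which sets C9 with CH2OAr trans to the C10 methyl.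

**Compound list**
1 | 4-pentyn-1-ol | C#CCCCO | starting material
2 | (E)-5-(dimethylalumanyl)-4-methylpent-4-en-1-yl dimethylaluminium alkoxide | C[Al](C)OCCC/C(C)=C/[Al](C)C | intermediate
3 | (E)-5-iodo-4-methylpent-4-en-1-ol | OCCC/C(C)=C/I | intermediate
4 | (E)-5-iodo-4-methylpent-4-enal | O=CCC/C(C)=C/I | intermediate
5 | (E)-5-iodo-4-methylpent-4-enoic acid | OC(=O)CC/C(C)=C/I | intermediate
6 | 4-(2-methylprop-1-en-1-yl)morpholine | CC(C)=CN1CCOCC1 | starting material
7 | (E)-5-iodo-4-methylpent-4-enoyl chloride | ClC(=O)CC/C(C)=C/I | intermediate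
8 | 4-[(E)-7-iodo-2,2,6-trimethyl-3-oxohept-6-enylidene]morpholin-4-ium chloride | O=C(CC/C(C)=C/I)C(C)(C)C=[N+]1CCOCC1.[Cl-] | intermediate
9 | (E)-7-iodo-2,2,6-trimethyl-3-oxohept-6-enal | O=CC(C)(C)C(=O)CC/C(C)=C/I | intermediate
10 | diethylphosphonoacetic acid | CCOP(=O)(CC(=O)O)OCC | starting material
11 | (R)-4-benzyloxazolidin-2-one | O=C1N[C@H](Cc2ccccc2)CO1 | starting material
12 | diethylphosphonoacetic pivalic anhydride | CCOP(=O)(CC(=O)OC(=O)C(C)(C)C)OCC | intermediate
13 | (R)-4-benzyl-3-[2-(diethoxyphosphoryl)acetyl]oxazolidin-2-one | CCOP(=O)(OCC)CC(=O)N1[C@H](Cc2ccccc2)COC1=O | intermediate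
14 | (R)-4-benzyl-3-[(2E,8E)-9-iodo-4,4,8-trimethyl-5-oxonona-2,8-dienoyl]oxazolidin-2-one | I/C=C(\C)CCC(=O)C(C)(C)/C=C/C(=O)N1[C@H](Cc2ccccc2)COC1=O | intermediate
15 | 2-bromoallyltrimethylsilane | C=C(Br)C[Si](C)(C)C | starting material
16 | [3-(trimethylsilyl)prop-1-en-2-yl]magnesium bromide | C=C([Mg]Br)C[Si](C)(C)C | intermediate
17 | [3-(trimethylsilyl)prop-1-en-2-yl]zinc bromide | C=C([Zn]Br)C[Si](C)(C)C | intermediate
18 | (R)-4-benzyl-3-[(2E,8E)-4,4,8-trimethyl-5-oxo-10-(trimethylsilylmethyl)undeca-2,8,10-trienoyl]oxazolidin-2-one | C=C(C[Si](C)(C)C)/C=C(\C)CCC(=O)C(C)(C)/C=C/C(=O)N1[C@H](Cc2ccccc2)COC1=O | intermediate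
19 | (R)-4-benzyl-3-{[(5S,6R,10S)-3-oxo-12-trimethylsilyl-11-nordrim-8-en-6-yl]carbonyl}oxazolidin-2-one | C[Si](C)(C)CC1=C[C@]2(C)CCC(=O)C(C)(C)[C@H]2[C@H](C(=O)N3[C@H](Cc4ccccc4)COC3=O)C1 | intermediate
20 | (5S,6R,10S)-3-oxo-12-trimethylsilyl-11-nordrim-8-ene-6-carboperoxoic acid | C[Si](C)(C)CC1=C[C@]2(C)CCC(=O)C(C)(C)[C@H]2[C@H](C(=O)OO)C1 | intermediate
21 | (5S,6R,10S)-3-oxo-12-trimethylsilyl-11-nordrim-8-ene-6-carboxylic acid | C[Si](C)(C)CC1=C[C@]2(C)CCC(=O)C(C)(C)[C@H]2[C@H](C(=O)O)C1 | intermediate
22 | 2-thioxopyridin-1(2H)-yl (5S,6R,10S)-3-oxo-12-trimethylsilyl-11-nordrim-8-ene-6-carboxylate | C[Si](C)(C)CC1=C[C@]2(C)CCC(=O)C(C)(C)[C@H]2[C@H](C(=O)ON3C=CC=CC3=S)C1 | intermediate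
23 | (5S,10S)-12-trimethylsilyl-11-nordrim-8-en-3-one | C[Si](C)(C)CC1=C[C@]2(C)CCC(=O)C(C)(C)[C@H]2CC1 | intermediate
24 | (5S,10S)-2-hydroxy-12-trimethylsilyl-11-nordrima-1,8-dien-3-one | C[Si](C)(C)CC1=C[C@]2(C)C=C(O)C(=O)C(C)(C)[C@H]2CC1 | intermediate
25 | (2R,3S,5S,10S)-12-trimethylsilyl-11-nordrim-8-ene-2,3-diol | C[Si](C)(C)CC1=C[C@]2(C)C[C@@H](O)[C@@H](O)C(C)(C)[C@H]2CC1 | intermediate
26 | 2,3-O-(1-methoxyethylidene) derivative of 25 (orthoester carbon as a mixture) | C[Si](C)(C)CC1=C[C@]2(C)C[C@H]3OC(C)(OC)O[C@H]3C(C)(C)[C@H]2CC1 | intermediate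
27 | (2R,3S,5S,10S)-3-hydroxy-12-trimethylsilyl-11-nordrim-8-en-2-yl acetate | C[Si](C)(C)CC1=C[C@]2(C)C[C@@H](OC(C)=O)[C@@H](O)C(C)(C)[C@H]2CC1 | intermediate
28 | (2R,5S,10S)-3-oxo-12-trimethylsilyl-11-nordrim-8-en-2-yl acetate | C[Si](C)(C)CC1=C[C@]2(C)C[C@@H](OC(C)=O)C(=O)C(C)(C)[C@H]2CC1 | intermediate
29 | isofraxidin (7-hydroxy-6,8-dimethoxycoumarin) | Oc1c(OC)cc2ccc(=O)oc2c1OC | starting material
30 | 6,8-dimethoxy-7-[(methylsulfanyl)methoxy]coumarin | CSCOc1c(OC)cc2ccc(=O)oc2c1OC | intermediate
31 | 7-(chloromethoxy)-6,8-dimethoxycoumarin | ClCOc1c(OC)cc2ccc(=O)oc2c1OC | intermediate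
32 | (2R,5S,9S,10R)-11-[(6,8-dimethoxy-2-oxo-2H-chromen-7-yl)oxy]-3-oxodrim-8(12)-en-2-yl acetate | C=C1CC[C@@H]2C(C)(C)C(=O)[C@H](OC(C)=O)C[C@@]2(C)[C@H]1COc1c(OC)cc2ccc(=O)oc2c1OC | target

**Step count**
Total step count: 16.
Longest linear sequence: 13 steps (1–3, 5–13, 16).

**Steps most likely to fail**

Step 7. The C5–C10 bond joins a neopentyl carbon to a fully substituted diene terminus. The cycloaddition may therefore be slow enough for Lewis acid induced loss of the silyl group, intermolecular conjugate allylation or erosion of the endo preference to compete.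
- The fallback sets out from 9 and comes back at 23. It replaces the chelating imide by an enal that is activated covalently and without metal.
- Wittig olefination of 9 with (triphenylphosphoranylidene)acetaldehyde (toluene, 80 °C) would give (2E,8E)-9-iodo-4,4,8-trimethyl-5-oxonona-2,8-dienal F1.
- Negishi coupling with 17 as in step 6 would give (2E,8E)-4,4,8-trimethyl-5-oxo-10-(trimethylsilylmethyl)undeca-2,8,10-trienal F2.
- Iminium catalysis with (2R,5R)-5-benzyl-2-tert-butyl-3-methylimidazolidin-4-one trifluoroacetate (MeCN–H2O, rt) shields the C6 Si face. It would close both rings to (5S,6R,10S)-3-oxo-12-trimethylsilyl-11-nordrim-8-ene-6-carbaldehyde F3.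
- Tsuji–Wilkinson decarbonylation with RhCl(PPh3)3 (toluene, reflux) would then give 23.

Step 16. Ionisation of the aryl chloromethyl ether may lead to Friedel–Crafts self-alkylation of the electron-rich coumarin. Trace acid may also protodesilylate the allylsilane before the hindered C9 can react.
- The fallback sets out from 28 and comes back at 32. It separates C–C and C–O bond formation.
- Hosomi–Sakurai hydroxymethylation of 28 with formaldehyde (paraformaldehyde, Me2AlCl, CH2Cl2, −78 °C), again anti to the C10 methyl, would give (2R,5S,9S,10R)-11-hydroxy-3-oxodrim-8(12)-en-2-yl acetate F4.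
- Mitsunobu etherification of F4 with 29 (PPh3, DIAD, toluene, 0 °C to rt) would give 32.

Step 11. The reduction may stall at a ketol, or hydride may reach one of the two carbonyl carbons from the methyl-bearing face, which would scramble C2 or C3.
- The fallback sets out from 24 and comes back at 28. It sets C2 by delivery of hydrogen to a C=C bond instead of a C=O bond.
- Acetylation of 24 (Ac2O, pyridine, DMAP) would give (5S,10S)-3-oxo-12-trimethylsilyl-11-nordrima-1,8-dien-2-yl acetate F5.
- Hydrogenation over Pd/C (H2 1 atm, EtOAc) would add hydrogen to C1=C2 from the face opposite the C10 methyl. The hindered C8=C9 bond should stay behind, and the acetate is left on the methyl-bearing face as in 28.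

**Further compounds**
F1 | step 7 | (2E,8E)-9-iodo-4,4,8-trimethyl-5-oxonona-2,8-dienal | O=C/C=C/C(C)(C)C(=O)CC/C(C)=C/I
F2 | step 7 | (2E,8E)-4,4,8-trimethyl-5-oxo-10-(trimethylsilylmethyl)undeca-2,8,10-trienal | C=C(C[Si](C)(C)C)/C=C(\C)CCC(=O)C(C)(C)/C=C/C=O
F3 | step 7 | (5S,6R,10S)-3-oxo-12-trimethylsilyl-11-nordrim-8-ene-6-carbaldehyde | C[Si](C)(C)CC1=C[C@]2(C)CCC(=O)C(C)(C)[C@H]2[C@H](C=O)C1
F4 | step 16 | (2R,5S,9S,10R)-11-hydroxy-3-oxodrim-8(12)-en-2-yl acetate | C=C1CC[C@@H]2C(C)(C)C(=O)[C@H](OC(C)=O)C[C@@]2(C)[C@H]1CO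
F5 | step 11 | (5S,10S)-3-oxo-12-trimethylsilyl-11-nordrima-1,8-dien-2-yl acetate | C[Si](C)(C)CC1=C[C@]2(C)C=C(OC(C)=O)C(=O)C(C)(C)[C@H]2CC1
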